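## Analysis of the target

The target 32 is a (2S)-flavanone: a benzene ring A fused to the dihydropyranone ring C, which carries the phenyl ring B at C2. Ring A is a fully substituted phloroglucinol, with oxygen at C5 (OH), C7 (OH) and C8a (the ring ether O1), 2,3-dihydroxybenzyl arms on C6 and C8, and the acyl carbon C4 on C4a. C2 is the only stereocenter. It is a benzylic ether carbon β to the ketone, so base can open ring C by retro-oxa-Michael reaction to the achiral chalcone and erase it. The six phenols, four of them in two catechols, make the free compound oxidation-sensitive, so they should be unveiled only in the last step. Two things make the synthesis hard. The first is a hexasubstituted ring A in which three oxygens must be told apart and two identical arms must go to C6 and C8 but not to C4a. The second is a labile stereocenter that must have a secure configuration and should not meet base once ring C exists. The strategy rests on the six carbons C4a, C5, C6, C7, C8 and C8a of ring A. A phenol carbon (C5) flanked by an unsubstituted carbon (C4a) and an alkyl-bearing carbon (C6), with an oxygen at C7 and a substituted C8/C8a pair, is the pattern that a cyclobutenone–siloxyalkyne benzannulation delivers. The O1–C2 ether can ride in on the cyclobutenone as a purchased (S)-alcohol.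

## Retrosynthetic reasoning

**32 from 31.** The six phenolic O–H bonds are traced back to six O-benzyl bonds in flavanone 31. One protecting group for all six phenols allows a single neutral hydrogenolysis at the end. No base then touches the flavanone, so C2 cannot racemise through ring opening, and the catechols appear last.

**31 from 29 (through 30).** Ring C is opened at C4–C4a. This is the only ring C bond that can be made by electrophilic substitution at the single free carbon of ring A, which lies ortho to two ether oxygens and para to the third. Cutting O1–C2 instead would put the creation of the stereocenter late. Cutting C2–C3 or C3–C4 would require an acyl group on the hexasubstituted ring beforehand. The forward reaction is an intramolecular Friedel–Crafts acylation of acid 29 through mixed anhydride 30. It must be mild enough to spare the benzyl ethers and the β-aryloxy acid.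

**29 from 26 (through 27 and 28).** The carboxyl carbon, the future C4, is traced to the internal carbon of a terminal alkene, with loss of the terminal CH2. The alkene is a carboxyl surrogate that survives organolithium reagents, ketene 17 and the heat of the benzannulation, and it comes with the commercial alcohol 9. The forward sequence is dihydroxylation–cleavage to aldehyde 28 via diol 27, then oxidation to 29.

**26 from 23 (through 24 and 25).** The benzyl ethers at the C5 and C7 oxygens are traced to the free phenol and the silyl ether of 23. The exchange of silyl for benzyl is placed here, before ring C exists, so that all basic and fluoride chemistry is finished while C2 is still a simple, non-enolisable ether carbon.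

**23 from 18 and 8 (key disconnection).** Ring A is cut at C5–C6, C7–C8 and C4a–C5. Cyclobutenone 18 then supplies C5 (its carbonyl carbon), C4a (its CH2), C8a (carrying the chiral ether) and C8 (carrying one arm). Siloxyalkyne 8 supplies C6 (carrying the other arm) and C7 (carrying the silyloxy group). The gain is that all five substituents of ring A are fixed by the connectivity of two open-chain partners, and the three oxygens emerge differentiated as phenol, silyl ether and chiral alkyl ether. The forward cascade (19, 20, 21, 22) must deliver one regiochemistry in the ketene–alkyne union and must leave the benzylic ether carbon untouched.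

**18 from 16 and 17.** The cyclobutenone is cut at the C3–C4 and C1–C2 bonds into ynol ether 16 and ketene 17. The polarisation of the ynol ether decides that the alkoxy group ends up at C3 and the benzyl group at C2.

**16 from 13 and 4 (through 14 and 15), and 13 from 9 and 10 (through 11 and 12).** The propargylic C–C bond, the future C8–CH2 bond, is cut to give lithium alkoxyacetylide 15 and benzylic bromide 4. The O–C(sp) bond, the future O1–C8a bond, is cut to give alcohol 9 and trichloroethylene 10 by way of dichlorovinyl ether 13. The stereocenter is bought with 9 and its C–O bond is never broken.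

**8 from 5 (through 6 and 7), and 5 from 4.** The C–O bond of the siloxyalkyne is traced to oxidation of acetylide 6 to ynolate 7. An ester homologation was avoided here because it would start from an arylacetic ester, which is readily enolised. The terminal alkyne 5 comes from bromide 4 by the future C6–CH2 bond.

**4 from 1 (through 2 and 3).** Both arms derive from one aldehyde, 1, by benzylation, reduction and bromination. Bromide 4 is the common electrophile for the two halves.

## Alternatives that were turned down

**Alternative 1:** Ring C of a flavone is cut at C4a–C4, C3–C4 and O1–C2. This leads to the iodophenol A2 (3,5-bis(benzyloxy)-2,4-bis[2,3-bis(benzyloxy)benzyl]-6-iodophenol), phenylacetylene A3 and carbon monoxide A4.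
- Forward key step: a carbonylative coupling of A2, A4 and A3 under PdCl2(PPh3)2 and a secondary amine. The acylpalladium species is captured by the alkyne and the phenol oxygen closes ring C in the 6-endo mode to give flavone A1 (5,7-bis(benzyloxy)-6,8-bis[2,3-bis(benzyloxy)benzyl]flavone).
- For: three bonds and ring C are made in one catalytic operation, rings B and C come from very cheap components, and no thermal pericyclic cascade is needed.
- Against: A1 is planar at C2. The only stereocenter would have to be made afterwards by an enantioselective conjugate reduction of a 2-aryl chromone that has a C5 benzyloxy group beside the carbonyl and a C8 arm beside O1. Poor facial discrimination and over-reduction of the ketone are both to be expected, and the flavanone would be formed under conditions in which it can reopen.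
- Against: A2 is itself the hard part. It needs one free and two benzylated ring oxygens and two arms on C6 and C8 but not on C4a. Electrophilic benzylation of a symmetrical trioxygenated ring does not make that distinction, so A2 would require a long preparation with many protecting-group steps.
- Against: oxidative addition into the di-ortho-substituted C–I bond is slow, and 5-exo closure competes.
- Comparison: Alternative 1 is stronger in convergence and in catalytic bond economy for ring C. The chosen route offers instead a stereocenter that is bought and only carried, and a ring A whose pattern is dictated by the mechanism of its formation. The step counts would be similar only if A2 were short to make, which its structure makes unlikely.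

**Alternative 2:** Both catechol rings are removed. Each is traced to cyclohexane-1,2-dione A7 and an aldehyde carbon of 2,4,6-tris(benzyloxy)isophthalaldehyde A6, so the bonds cut are those from the two future CH2 carbons to the six-membered rings.
- Forward key step: a double aldol condensation of A6 with A7. The primary condensation products tautomerise (isoaromatisation) to bis-catechol A5 (3,3'-{[2,4,6-tris(benzyloxy)-1,3-phenylene]bis(methylene)}bis(benzene-1,2-diol)).
- For: this is the shortest access to the two 3-benzylcatechol arms. It uses a cheap dione, places the arms on C6 and C8 without ambiguity and gives the catechols unprotected. On cost and protecting-group economy for the arms it is better than the chosen route, which spends steps 1–5 and 7 on bromide 4 and its derivatives.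
- Against: the step solves the part of the molecule that is not the problem. After A5, ring C and C2 are still missing. The catechols must be protected, C4a acylated, one flanking benzyl ether removed and the enone built. Ring C must then be closed by an oxa-Michael addition that has to be enantioselective although it is reversible, which is the very process by which flavanones racemise.
- Against: the three ring A oxygens leave the key step undifferentiated. The symmetry of A5 helps, since the two oxygens ortho to C4a are equivalent. The double condensation must also take place at aldehydes that are each flanked by two benzyloxy groups.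
- Comparison: the chosen strategy gives up the cheaper arms. In return ring A is formed with its oxygens differentiated and with O1 already bonded to a C2 of fixed configuration. Alternative 2 would need about eight more steps after A5, one of them an unsolved asymmetric step.

**Alternative 3:** Ring C of a flavan is cut at O1–C2 and C3–C4. This gives the salicylaldehyde A9 (4,6-bis(benzyloxy)-3,5-bis[2,3-bis(benzyloxy)benzyl]-2-hydroxybenzaldehyde), styrene A10 and trimethyl orthoformate A11.
- Forward key step: A9 and A11 with a chiral Brønsted acid give the methoxy ortho-quinone methide A12 (3,5-bis(benzyloxy)-2,4-bis[2,3-bis(benzyloxy)benzyl]-6-(methoxymethylidene)cyclohexa-2,4-dien-1-one). A12 adds A10 across O1 and C4 in a hetero-[4+2] cycloaddition to give the 2,4-cis chroman A8 ((2S,4S)-5,7-bis(benzyloxy)-6,8-bis[2,3-bis(benzyloxy)benzyl]-4-methoxy-2-phenylchroman).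
- For: the step is convergent. Ring C and the C2 stereocenter are made together from cheap achiral partners under catalyst control, and the polarisation of A10 fixes phenyl at C2. On convergence and on creating C2 catalytically it is stronger than the chosen route.
- Against: A8 is at the wrong oxidation level at C4. Cleavage of the benzylic methyl ether and oxidation are needed, passing through a 4-oxygenated flavan that ionises easily on so electron-rich a ring.
- Against: the enantioselectivity would depend on a chiral counter-anion discriminating the faces of A12. A12 is flanked by the C5 benzyloxy group and carries a bulky arm next to O1, so the ion-pair organisation is hard to predict.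
- Against: A9 is again a hexasubstituted arene with one oxygen differentiated, and it poses the same assembly problem as A2.
- Comparison: the chosen route creates no stereocenter at all. That is less ambitious chemistry but more secure for a single-enantiomer target, and it builds the hexasubstituted ring instead of presupposing it.

Key step: step 9

Assumption: ketene 17 is generated as needed by pyrolysis of acetone and passed into the reaction as a gas; alcohol 9 is purchased as the single (S)-enantiomer.

## Route

Step 1
Reactants: 1 2,3-dihydroxybenzaldehyde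
Product: 2 2,3-bis(benzyloxy)benzaldehyde
Conditions: BnBr, K2CO3, DMF, 60 °C
Reagents that add atoms: benzyl bromide, BrCc1ccccc1
Why: Williamson etherification of both phenols; the aldehyde is not enolisable and the hydrogen-bonded 2-OH is alkylated on warming in DMF.

Step 2
Reactants: 2 2,3-bis(benzyloxy)benzaldehyde
Product: 3 [2,3-bis(benzyloxy)phenyl]methanol
Conditions: NaBH4, MeOH/THF, 0 °C
Reagents that add atoms: none
Why: Hydride reduction of an aryl aldehyde; benzyl ethers are inert.

Step 3
Reactants: 3 [2,3-bis(benzyloxy)phenyl]methanol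
Product: 4 1,2-bis(benzyloxy)-3-(bromomethyl)benzene
Conditions: PBr3, Et2O, 0 °C
Reagents that add atoms: phosphorus tribromide, BrP(Br)Br
Why: The benzylic alcohol is converted into the bromide through its phosphite ester and SN2 displacement by bromide; the low temperature and short contact time should keep the aryl benzyl ethers intact.

Step 4
Reactants: 4 1,2-bis(benzyloxy)-3-(bromomethyl)benzene
Product: 5 1,2-bis(benzyloxy)-3-(prop-2-yn-1-yl)benzene
Conditions: HC≡CMgBr (excess), CuCl (cat.), THF, 50 °C
Reagents that add atoms: ethynylmagnesium bromide, C#C[Mg]Br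
Why: Copper-catalysed cross-coupling of a benzylic bromide with an alkynyl Grignard reagent; excess Grignard reagent suppresses double benzylation and a non-basic work-up avoids propargyl–allenyl isomerisation.

Step 5
Reactants: 5 1,2-bis(benzyloxy)-3-(prop-2-yn-1-yl)benzene
Product: 8 3-[2,3-bis(benzyloxy)phenyl]prop-1-ynyl triisopropylsilyl ether, via lithium acetylide 6 (not isolated), via lithium ynolate 7 (not isolated)
Conditions: n-BuLi, THF, −78 °C; t-BuOOLi (from t-BuOOH, LiN(SiMe3)2), −78 → 0 °C; TIPSOTf, −78 → 0 °C
Reagents that add atoms: tert-butyl hydroperoxide, CC(C)(C)OO; triisopropylsilyl trifluoromethanesulfonate, CC(C)[Si](OS(=O)(=O)C(F)(F)F)(C(C)C)C(C)C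
Why: Deprotonation of the terminal alkyne gives 6, electrophilic oxygen transfer from lithium tert-butyl peroxide gives ynolate 7, and the bulky silyl triflate silylates 7 on oxygen rather than carbon; this is the acetylide-oxidation route to siloxyalkynes and it avoids an enolisable arylacetic ester.

Step 6
Reactants: 9 (S)-1-phenylbut-3-en-1-ol; 10 trichloroethylene
Product: 13 (S)-[1-((E)-1,2-dichlorovinyloxy)but-3-enyl]benzene, via potassium alkoxide 11 (not isolated), via dichloroethyne 12 (not isolated)
Conditions: KH, THF, 0 °C; then 10, −50 °C → rt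
Reagents that add atoms: none
Why: Alkoxide 11 dehydrochlorinates trichloroethylene to dichloroethyne 12 and adds to it in anti fashion, which should give the (E)-dichlorovinyl ether; the carbinol C–O bond is not touched, so the S configuration is retained.

Step 7
Reactants: 13 (S)-[1-((E)-1,2-dichlorovinyloxy)but-3-enyl]benzene; 4 1,2-bis(benzyloxy)-3-(bromomethyl)benzene
Product: 16 1,2-bis(benzyloxy)-3-{3-[(S)-1-phenylbut-3-enyloxy]prop-2-yn-1-yl}benzene, via chloroalkynyl ether 14 (not isolated), via lithium alkoxyacetylide 15 (not isolated)
Conditions: n-BuLi (2.1 equiv), THF, −78 → −40 °C; then 4, HMPA, −78 → 0 °C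
Reagents that add atoms: none
Why: The first equivalent of n-BuLi removes the vinylic proton and chloride leaves to give 14, the second performs chlorine–lithium exchange to acetylide 15, and 15 is C-alkylated by the benzylic bromide in the presence of HMPA (ynol ether synthesis from dichlorovinyl ethers). The product is a benzylic alkynyl ether, so it is kept below room temperature and used at once to avoid sigmatropic rearrangement.

Step 8
Reactants: 16 1,2-bis(benzyloxy)-3-{3-[(S)-1-phenylbut-3-enyloxy]prop-2-yn-1-yl}benzene; 17 ketene
Product: 18 2-[2,3-bis(benzyloxy)benzyl]-3-[(S)-1-phenylbut-3-enyloxy]cyclobut-2-en-1-one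
Conditions: 17 (gas, from pyrolysis of acetone), CH2Cl2, 0 °C
Reagents that add atoms: none
Why: Thermal [2+2] cycloaddition of ketene with an ynol ether; the nucleophilic β-carbon of the ynol ether, which bears the benzyl group, bonds to the ketene carbonyl carbon, so the alkoxy group ends up at C3 and the benzyl group at C2 of the cyclobutenone.

Step 9
Reactants: 18 2-[2,3-bis(benzyloxy)benzyl]-3-[(S)-1-phenylbut-3-enyloxy]cyclobut-2-en-1-one; 8 3-[2,3-bis(benzyloxy)phenyl]prop-1-ynyl triisopropylsilyl ether
Product: 23 2,4-bis[2,3-bis(benzyloxy)benzyl]-5-[(S)-1-phenylbut-3-enyloxy]-3-(triisopropylsilyloxy)phenol, via vinylketene 19 (not isolated), via 4-vinylcyclobutenone 20 (not isolated), via dienylketene 21 (not isolated), via cyclohexadienone 22 (not isolated)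
Conditions: 8 (1.5 equiv), toluene, 80 °C, then 135 °C, sealed tube
Reagents that add atoms: none
Why: Heating opens cyclobutenone 18 by 4π electrocyclic cleavage of its C1–C4 bond to vinylketene 19, whose ketene C=C bond undergoes a regioselective [2+2] cycloaddition with siloxyalkyne 8 to give 4-vinylcyclobutenone 20. A second 4π opening gives dienylketene 21, which closes ring A by thermal disrotatory 6π electrocyclisation (the C4a–C5 bond) to cyclohexadienone 22 and tautomerises to phenol 23; in flavanone numbering the cascade forms C5–C6, C7–C8 and C4a–C5. This is the Danheiser benzannulation, and the closest known case is the union of cyclobutenones with triisopropylsiloxyalkynes to give resorcinol monosilyl ethers; the 3-alkoxy group makes 18 a vinylogous ester, which is expected to open more slowly, hence the higher final temperature. No stereocenter is created: the quaternary carbon of 20 forms as both epimers and is destroyed when that ring opens, and the (S)-benzylic ether carbon takes no part. The step needs regiocontrol in the ketene–alkyne [2+2], and the polarisation of the siloxyalkyne secures it: its benzyl-bearing β-carbon is the nucleophilic terminus and bonds to the ketene carbonyl carbon, so the silyloxy carbon becomes C7 between the two arms. It also needs chemoselectivity for the siloxyalkyne over the tethered terminal alkene and over the product phenol, which the high nucleophilicity of 8, used in excess, should provide.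

Step 10
Reactants: 23 2,4-bis[2,3-bis(benzyloxy)benzyl]-5-[(S)-1-phenylbut-3-enyloxy]-3-(triisopropylsilyloxy)phenol
Product: 26 1,3-bis(benzyloxy)-2,4-bis[2,3-bis(benzyloxy)benzyl]-5-[(S)-1-phenylbut-3-enyloxy]benzene, via monobenzyl silyl ether 24 (not isolated), via tetrabutylammonium phenoxide 25 (not isolated)
Conditions: BnBr, K2CO3, DMF, rt; then TBAF (THF), BnBr, rt
Reagents that add atoms: benzyl bromide, BrCc1ccccc1
Why: Williamson benzylation of the single free phenol gives 24; fluoride then cleaves the aryl silyl ether to phenoxide 25, which is O-benzylated in the dipolar aprotic medium (one-pot desilylative alkylation). Placing this before ring C exists keeps fluoride and carbonate away from the base-labile flavanone, and an early loss of the silyl group would lead to the same product.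

Step 11
Reactants: 26 1,3-bis(benzyloxy)-2,4-bis[2,3-bis(benzyloxy)benzyl]-5-[(S)-1-phenylbut-3-enyloxy]benzene
Product: 28 (3S)-3-{3,5-bis(benzyloxy)-2,4-bis[2,3-bis(benzyloxy)benzyl]phenoxy}-3-phenylpropanal, via diol 27 (not isolated)
Conditions: OsO4 (cat.), NaIO4, 2,6-lutidine, dioxane/H2O, rt
Reagents that add atoms: osmium tetroxide, O=[Os](=O)(=O)=O; sodium periodate, [Na+].[O-]I(=O)(=O)=O
Why: Lemieux–Johnson oxidation: catalytic dihydroxylation of the only alkene to diol 27 and periodate cleavage to the aldehyde. The near-neutral medium should avoid β-elimination of the aryloxide, and the aldehyde is carried on crude.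

Step 12
Reactants: 28 (3S)-3-{3,5-bis(benzyloxy)-2,4-bis[2,3-bis(benzyloxy)benzyl]phenoxy}-3-phenylpropanal
Product: 29 (3S)-3-{3,5-bis(benzyloxy)-2,4-bis[2,3-bis(benzyloxy)benzyl]phenoxy}-3-phenylpropanoic acid
Conditions: NaClO2, NaH2PO4, 2-methyl-2-butene, t-BuOH/THF/H2O, 0 °C → rt
Reagents that add atoms: sodium chlorite, [Na+].[O-]Cl=O
Why: Pinnick oxidation at mildly acidic pH; 2-methyl-2-butene traps hypochlorous acid before it can chlorinate the electron-rich rings, and the conditions do not promote β-elimination.

Step 13
Reactants: 29 (3S)-3-{3,5-bis(benzyloxy)-2,4-bis[2,3-bis(benzyloxy)benzyl]phenoxy}-3-phenylpropanoic acid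
Product: 31 (2S)-5,7-bis(benzyloxy)-6,8-bis[2,3-bis(benzyloxy)benzyl]-2-phenylchroman-4-one, via mixed trifluoroacetic anhydride 30 (not isolated)
Conditions: (CF3CO)2O, CH2Cl2, 0 °C → rt
Reagents that add atoms: none
Why: Intramolecular Friedel–Crafts acylation through mixed anhydride 30; C4a is the only free position of ring A and is activated by two ortho and one para alkoxy group, so the six-membered ring C should close without a strong Lewis acid. C2 is not involved and keeps the S configuration.

Step 14
Reactants: 31 (2S)-5,7-bis(benzyloxy)-6,8-bis[2,3-bis(benzyloxy)benzyl]-2-phenylchroman-4-one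
Product: 32 (2S)-5,7-dihydroxy-6,8-bis(2,3-dihydroxybenzyl)-2-phenylchroman-4-one
Conditions: H2 (1 atm), 10% Pd/C, EtOAc/MeOH, rt
Reagents that add atoms: none
Why: Catalytic hydrogenolysis of the six aryl benzyl ethers under neutral conditions, so no base reaches C2; stopping at complete debenzylation should limit reduction of the C4 ketone and hydrogenolysis of the benzylic C2–O1 bond.

## Compound list

1 | 2,3-dihydroxybenzaldehyde | O=Cc1cccc(O)c1O | starting material
2 | 2,3-bis(benzyloxy)benzaldehyde | O=Cc1cccc(OCc2ccccc2)c1OCc1ccccc1 | intermediate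
3 | [2,3-bis(benzyloxy)phenyl]methanol | OCc1cccc(OCc2ccccc2)c1OCc1ccccc1 | intermediate
4 | 1,2-bis(benzyloxy)-3-(bromomethyl)benzene | BrCc1cccc(OCc2ccccc2)c1OCc1ccccc1 | intermediate
5 | 1,2-bis(benzyloxy)-3-(prop-2-yn-1-yl)benzene | C#CCc1cccc(OCc2ccccc2)c1OCc1ccccc1 | intermediate
6 | lithium 3-[2,3-bis(benzyloxy)phenyl]prop-1-yn-1-ide (not isolated) | [Li]C#CCc1cccc(OCc2ccccc2)c1OCc1ccccc1 | intermediate
7 | lithium 3-[2,3-bis(benzyloxy)phenyl]prop-1-yn-1-olate (not isolated) | [Li+].[O-]C#CCc1cccc(OCc2ccccc2)c1OCc1ccccc1 | intermediate
8 | 3-[2,3-bis(benzyloxy)phenyl]prop-1-ynyl triisopropylsilyl ether | CC(C)[Si](OC#CCc1cccc(OCc2ccccc2)c1OCc1ccccc1)(C(C)C)C(C)C | intermediate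
9 | (S)-1-phenylbut-3-en-1-ol | O[C@@H](CC=C)c1ccccc1 | starting material
10 | trichloroethylene | ClC=C(Cl)Cl | starting material
11 | potassium (S)-1-phenylbut-3-en-1-olate (not isolated) | [K+].[O-][C@@H](CC=C)c1ccccc1 | intermediate
12 | dichloroethyne (not isolated) | ClC#CCl | intermediate
13 | (S)-[1-((E)-1,2-dichlorovinyloxy)but-3-enyl]benzene | Cl/C=C(/Cl)O[C@@H](CC=C)c1ccccc1 | intermediate
14 | (S)-[1-(chloroethynyloxy)but-3-enyl]benzene (not isolated) | ClC#CO[C@@H](CC=C)c1ccccc1 | intermediate
15 | lithium 2-[(S)-1-phenylbut-3-enyloxy]ethyn-1-ide (not isolated) | [Li]C#CO[C@@H](CC=C)c1ccccc1 | intermediate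
16 | 1,2-bis(benzyloxy)-3-{3-[(S)-1-phenylbut-3-enyloxy]prop-2-yn-1-yl}benzene | C(#CO[C@@H](CC=C)c1ccccc1)Cc1cccc(OCc2ccccc2)c1OCc1ccccc1 | intermediate
17 | ketene (ethenone), generated from acetone | C=C=O | starting material
18 | 2-[2,3-bis(benzyloxy)benzyl]-3-[(S)-1-phenylbut-3-enyloxy]cyclobut-2-en-1-one | O=C1CC(O[C@@H](CC=C)c2ccccc2)=C1Cc1cccc(OCc2ccccc2)c1OCc1ccccc1 | intermediate
19 | 2-[2,3-bis(benzyloxy)benzyl]-3-[(S)-1-phenylbut-3-enyloxy]buta-1,3-dien-1-one (vinylketene, not isolated) | O=C=C(Cc1cccc(OCc2ccccc2)c1OCc1ccccc1)C(=C)O[C@@H](CC=C)c1ccccc1 | intermediate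
20 | 2,4-bis[2,3-bis(benzyloxy)benzyl]-4-{1-[(S)-1-phenylbut-3-enyloxy]vinyl}-3-(triisopropylsilyloxy)cyclobut-2-en-1-one (both epimers at C4, not isolated) | O=C1C(Cc2cccc(OCc3ccccc3)c2OCc2ccccc2)=C(O[Si](C(C)C)(C(C)C)C(C)C)C1(Cc1cccc(OCc2ccccc2)c1OCc1ccccc1)C(=C)O[C@@H](CC=C)c1ccccc1 | intermediate
21 | (3E)-2,4-bis[2,3-bis(benzyloxy)benzyl]-5-[(S)-1-phenylbut-3-enyloxy]-3-(triisopropylsilyloxy)hexa-1,3,5-trien-1-one (dienylketene, not isolated) | O=C=C(Cc1cccc(OCc2ccccc2)c1OCc1ccccc1)/C(O[Si](C(C)C)(C(C)C)C(C)C)=C(Cc1cccc(OCc2ccccc2)c1OCc1ccccc1)\C(=C)O[C@@H](CC=C)c1ccccc1 | intermediate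
22 | 2,4-bis[2,3-bis(benzyloxy)benzyl]-5-[(S)-1-phenylbut-3-enyloxy]-3-(triisopropylsilyloxy)cyclohexa-2,4-dien-1-one (not isolated) | O=C1CC(O[C@@H](CC=C)c2ccccc2)=C(Cc2cccc(OCc3ccccc3)c2OCc2ccccc2)C(O[Si](C(C)C)(C(C)C)C(C)C)=C1Cc1cccc(OCc2ccccc2)c1OCc1ccccc1 | intermediate
23 | 2,4-bis[2,3-bis(benzyloxy)benzyl]-5-[(S)-1-phenylbut-3-enyloxy]-3-(triisopropylsilyloxy)phenol | Oc1cc(O[C@@H](CC=C)c2ccccc2)c(Cc2cccc(OCc3ccccc3)c2OCc2ccccc2)c(O[Si](C(C)C)(C(C)C)C(C)C)c1Cc1cccc(OCc2ccccc2)c1OCc1ccccc1 | intermediate
24 | 1-(benzyloxy)-2,4-bis[2,3-bis(benzyloxy)benzyl]-5-[(S)-1-phenylbut-3-enyloxy]-3-(triisopropylsilyloxy)benzene (not isolated) | O(Cc1ccccc1)c1cc(O[C@@H](CC=C)c2ccccc2)c(Cc2cccc(OCc3ccccc3)c2OCc2ccccc2)c(O[Si](C(C)C)(C(C)C)C(C)C)c1Cc1cccc(OCc2ccccc2)c1OCc1ccccc1 | intermediate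
25 | tetrabutylammonium 3-(benzyloxy)-2,6-bis[2,3-bis(benzyloxy)benzyl]-5-[(S)-1-phenylbut-3-enyloxy]phenolate (not isolated) | CCCC[N+](CCCC)(CCCC)CCCC.[O-]c1c(Cc2cccc(OCc3ccccc3)c2OCc2ccccc2)c(OCc2ccccc2)cc(O[C@@H](CC=C)c2ccccc2)c1Cc1cccc(OCc2ccccc2)c1OCc1ccccc1 | intermediate
26 | 1,3-bis(benzyloxy)-2,4-bis[2,3-bis(benzyloxy)benzyl]-5-[(S)-1-phenylbut-3-enyloxy]benzene | O(Cc1ccccc1)c1cc(O[C@@H](CC=C)c2ccccc2)c(Cc2cccc(OCc3ccccc3)c2OCc2ccccc2)c(OCc2ccccc2)c1Cc1cccc(OCc2ccccc2)c1OCc1ccccc1 | intermediate
27 | (4S)-4-{3,5-bis(benzyloxy)-2,4-bis[2,3-bis(benzyloxy)benzyl]phenoxy}-4-phenylbutane-1,2-diol (both epimers at C2, not isolated) | O(Cc1ccccc1)c1cc(O[C@@H](CC(O)CO)c2ccccc2)c(Cc2cccc(OCc3ccccc3)c2OCc2ccccc2)c(OCc2ccccc2)c1Cc1cccc(OCc2ccccc2)c1OCc1ccccc1 | intermediate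
28 | (3S)-3-{3,5-bis(benzyloxy)-2,4-bis[2,3-bis(benzyloxy)benzyl]phenoxy}-3-phenylpropanal | O(Cc1ccccc1)c1cc(O[C@@H](CC=O)c2ccccc2)c(Cc2cccc(OCc3ccccc3)c2OCc2ccccc2)c(OCc2ccccc2)c1Cc1cccc(OCc2ccccc2)c1OCc1ccccc1 | intermediate
29 | (3S)-3-{3,5-bis(benzyloxy)-2,4-bis[2,3-bis(benzyloxy)benzyl]phenoxy}-3-phenylpropanoic acid | O(Cc1ccccc1)c1cc(O[C@@H](CC(=O)O)c2ccccc2)c(Cc2cccc(OCc3ccccc3)c2OCc2ccccc2)c(OCc2ccccc2)c1Cc1cccc(OCc2ccccc2)c1OCc1ccccc1 | intermediate
30 | (3S)-3-{3,5-bis(benzyloxy)-2,4-bis[2,3-bis(benzyloxy)benzyl]phenoxy}-3-phenylpropanoic trifluoroacetic anhydride (not isolated) | O(Cc1ccccc1)c1cc(O[C@@H](CC(=O)OC(=O)C(F)(F)F)c2ccccc2)c(Cc2cccc(OCc3ccccc3)c2OCc2ccccc2)c(OCc2ccccc2)c1Cc1cccc(OCc2ccccc2)c1OCc1ccccc1 | intermediate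
31 | (2S)-5,7-bis(benzyloxy)-6,8-bis[2,3-bis(benzyloxy)benzyl]-2-phenylchroman-4-one | O=C1C[C@@H](c2ccccc2)Oc2c(Cc3cccc(OCc4ccccc4)c3OCc3ccccc3)c(OCc3ccccc3)c(Cc3cccc(OCc4ccccc4)c3OCc3ccccc3)c(OCc3ccccc3)c21 | intermediate
32 | (2S)-5,7-dihydroxy-6,8-bis(2,3-dihydroxybenzyl)-2-phenylchroman-4-one | O=C1C[C@@H](c2ccccc2)Oc2c(Cc3cccc(O)c3O)c(O)c(Cc3cccc(O)c3O)c(O)c21 | target

## Step count and least certain steps

Total step count: 14. Longest linear sequence: 11 steps (steps 1, 2, 3, 4, 5, 9, 10, 11, 12, 13, 14; the branch through steps 7 and 8 is equally long).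

**Step 9 (key step).** The ring opening of the vinylogous-ester cyclobutenone 18 may be too slow at temperatures that the siloxyalkyne tolerates. Conversion would then stall while 8 drifts to a silylketene by 1,3-silyl shift, or the vinylketene would be intercepted by the product phenol as an aryl ester. Intramolecular capture of the ketene by the tethered alkene is a lesser concern. The fallback gives up the benzannulation and sets out from aldehyde 1. NaBH4 in methanol should reduce 1 to 3-(hydroxymethyl)benzene-1,2-diol F1. F1 (about 2.5 equiv) is then heated with purchased (2S)-pinocembrin (O=C1C[C@@H](c2ccccc2)Oc2cc(O)cc(O)c21) and ZnCl2 in dioxane. Each equivalent of F1 should form an ortho-quinone methide that alkylates the nucleophilic C6 and C8 positions of the flavanone. Under these acidic conditions C2 is not at risk. The double adduct is the target, so the fallback comes back to the route at 32. Its price is a separation from the mono-alkylated flavanones.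

**Step 7.** The secondary benzylic alkynyl ether may undergo sigmatropic rearrangement or fragmentation during the alkylation and isolation, or the alkylation of the hindered alkoxyacetylide may be sluggish enough for decomposition to compete. The fallback sets out from bromide 4 and forms the chiral ether bond last. Lithium ethoxyacetylide (from ethoxyacetylene and n-BuLi) is alkylated with 4 in THF/HMPA to give the robust 1,2-bis(benzyloxy)-3-(3-ethoxyprop-2-yn-1-yl)benzene F2. Ketene 17 converts F2 into 2-[2,3-bis(benzyloxy)benzyl]-3-ethoxycyclobut-2-en-1-one F3. Dilute HCl in THF hydrolyses F3 to the vinylogous acid 2-[2,3-bis(benzyloxy)benzyl]-3-hydroxycyclobut-2-en-1-one F4. A Mitsunobu reaction of F4 with (R)-1-phenylbut-3-en-1-ol (O[C@H](CC=C)c1ccccc1; PPh3, DIAD, THF, 0 °C) should alkylate the enol oxygen with inversion and so come back to the route at cyclobutenone 18. Because F4 is symmetrical, only one O-alkyl product is possible. Some erosion of enantiopurity at the benzylic carbon would have to be checked.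

**Step 5.** Deprotonation of 5 may be accompanied by propargyl–allenyl isomerisation, oxygen transfer to the acetylide may be incomplete, or silylation may occur partly on carbon. The fallback sets out from bromide 4 and reaches the same ynolate by ester homologation. Carbonylation of 4 (CO, EtOH, PdCl2(PPh3)2, K2CO3, 60 °C) gives ethyl 2-[2,3-bis(benzyloxy)phenyl]acetate F5. Addition of LiCHBr2 (from CH2Br2 and lithium 2,2,6,6-tetramethylpiperidide, −78 °C) gives, after LiN(SiMe3)2, the enolate of 3-[2,3-bis(benzyloxy)phenyl]-1,1-dibromopropan-2-one F6. Bromine–lithium exchange with n-BuLi and rearrangement on warming (Kowalski homologation) gives ynolate 7. The fallback thus comes back to the route at 7, which is silylated as in step 5 to 8. Its own weak point is competing enolisation of F5.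

**Step 13.** The activated acyl derivative may lose the electron-rich aryloxide by β-elimination, or the acid may remove or shift benzyl groups, in particular the one ortho to the new ketone. The fallback sets out from acid 29 and reverses the polarity of the ring closure. NBS (1 equiv, MeCN, 0 °C) should brominate the only free, strongly activated ring A position to give (3S)-3-{3,5-bis(benzyloxy)-2,4-bis[2,3-bis(benzyloxy)benzyl]-6-bromophenoxy}-3-phenylpropanoic acid F7. Coupling with MeNHOMe·HCl (EDC, i-Pr2NEt) gives (3S)-3-{3,5-bis(benzyloxy)-2,4-bis[2,3-bis(benzyloxy)benzyl]-6-bromophenoxy}-N-methoxy-N-methyl-3-phenylpropanamide F8. Bromine–lithium exchange with t-BuLi at −78 °C and attack of the aryllithium on the amide (Parham cyclisation) gives, after acidic work-up of the stable tetrahedral adduct, flavanone 31, where the fallback comes back to the route. No enolisable ketone is exposed to base in this sequence.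

**Step 14.** Hydrogenolysis may also cleave the benzylic C2–O1 bond or reduce the C4 ketone before the last, hindered benzyl ethers are removed. The fallback sets out from 31 and replaces reductive cleavage by Lewis-acid cleavage. BCl3 with pentamethylbenzene as cation scavenger in CH2Cl2 at −78 °C should remove all six benzyl groups and come back to the route at 32. It makes no new compound (entry F0).

## Further compounds

F1 | step 9 | 3-(hydroxymethyl)benzene-1,2-diol | OCc1cccc(O)c1O
F2 | step 7 | 1,2-bis(benzyloxy)-3-(3-ethoxyprop-2-yn-1-yl)benzene | CCOC#CCc1cccc(OCc2ccccc2)c1OCc1ccccc1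
F3 | step 7 | 2-[2,3-bis(benzyloxy)benzyl]-3-ethoxycyclobut-2-en-1-one | CCOC1=C(Cc2cccc(OCc3ccccc3)c2OCc2ccccc2)C(=O)C1
F4 | step 7 | 2-[2,3-bis(benzyloxy)benzyl]-3-hydroxycyclobut-2-en-1-one | OC1=C(Cc2cccc(OCc3ccccc3)c2OCc2ccccc2)C(=O)C1
F5 | step 5 | ethyl 2-[2,3-bis(benzyloxy)phenyl]acetate | CCOC(=O)Cc1cccc(OCc2ccccc2)c1OCc1ccccc1
F6 | step 5 | 3-[2,3-bis(benzyloxy)phenyl]-1,1-dibromopropan-2-one | BrC(Br)C(=O)Cc1cccc(OCc2ccccc2)c1OCc1ccccc1
F7 | step 13 | (3S)-3-{3,5-bis(benzyloxy)-2,4-bis[2,3-bis(benzyloxy)benzyl]-6-bromophenoxy}-3-phenylpropanoic acid | O(Cc1ccccc1)c1c(Br)c(O[C@@H](CC(=O)O)c2ccccc2)c(Cc2cccc(OCc3ccccc3)c2OCc2ccccc2)c(OCc2ccccc2)c1Cc1cccc(OCc2ccccc2)c1OCc1ccccc1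
F8 | step 13 | (3S)-3-{3,5-bis(benzyloxy)-2,4-bis[2,3-bis(benzyloxy)benzyl]-6-bromophenoxy}-N-methoxy-N-methyl-3-phenylpropanamide | O(Cc1ccccc1)c1c(Br)c(O[C@@H](CC(=O)N(C)OC)c2ccccc2)c(Cc2cccc(OCc3ccccc3)c2OCc2ccccc2)c(OCc2ccccc2)c1Cc1cccc(OCc2ccccc2)c1OCc1ccccc1
F0 | step 14 | none | none
A1 | alternative 1 | 5,7-bis(benzyloxy)-6,8-bis[2,3-bis(benzyloxy)benzyl]flavone | O=c1cc(-c2ccccc2)oc2c(Cc3cccc(OCc4ccccc4)c3OCc3ccccc3)c(OCc3ccccc3)c(Cc3cccc(OCc4ccccc4)c3OCc3ccccc3)c(OCc3ccccc3)c12
A2 | alternative 1 | 3,5-bis(benzyloxy)-2,4-bis[2,3-bis(benzyloxy)benzyl]-6-iodophenol | Oc1c(I)c(OCc2ccccc2)c(Cc2cccc(OCc3ccccc3)c2OCc2ccccc2)c(OCc2ccccc2)c1Cc1cccc(OCc2ccccc2)c1OCc1ccccc1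
A3 | alternative 1 | phenylacetylene | C#Cc1ccccc1
A4 | alternative 1 | carbon monoxide | [C-]#[O+]
A5 | alternative 2 | 3,3'-{[2,4,6-tris(benzyloxy)-1,3-phenylene]bis(methylene)}bis(benzene-1,2-diol) | Oc1cccc(Cc2c(OCc3ccccc3)cc(OCc3ccccc3)c(Cc3cccc(O)c3O)c2OCc2ccccc2)c1O
A6 | alternative 2 | 2,4,6-tris(benzyloxy)isophthalaldehyde | O=Cc1c(OCc2ccccc2)cc(OCc2ccccc2)c(C=O)c1OCc1ccccc1
A7 | alternative 2 | cyclohexane-1,2-dione | O=C1CCCCC1=O
A8 | alternative 3 | (2S,4S)-5,7-bis(benzyloxy)-6,8-bis[2,3-bis(benzyloxy)benzyl]-4-methoxy-2-phenylchroman | CO[C@H]1C[C@@H](c2ccccc2)Oc2c(Cc3cccc(OCc4ccccc4)c3OCc3ccccc3)c(OCc3ccccc3)c(Cc3cccc(OCc4ccccc4)c3OCc3ccccc3)c(OCc3ccccc3)c21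
A9 | alternative 3 | 4,6-bis(benzyloxy)-3,5-bis[2,3-bis(benzyloxy)benzyl]-2-hydroxybenzaldehyde | O=Cc1c(O)c(Cc2cccc(OCc3ccccc3)c2OCc2ccccc2)c(OCc2ccccc2)c(Cc2cccc(OCc3ccccc3)c2OCc2ccccc2)c1OCc1ccccc1
A10 | alternative 3 | styrene | C=Cc1ccccc1
A11 | alternative 3 | trimethyl orthoformate | COC(OC)OC
A12 | alternative 3 | 3,5-bis(benzyloxy)-2,4-bis[2,3-bis(benzyloxy)benzyl]-6-(methoxymethylidene)cyclohexa-2,4-dien-1-one | COC=C1C(=O)C(Cc2cccc(OCc3ccccc3)c2OCc2ccccc2)=C(OCc2ccccc2)C(Cc2cccc(OCc3ccccc3)c2OCc2ccccc2)=C1OCc1ccccc1
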